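In a one-step world you compare two rate constants and are done. This flask runs on a catalyst that has to open first, and it comes in four set-ups:

all flasks: reagent 40.0 mM; precatalyst 2.8 mM

| run | starting material | second substrate | time | remark |
|---|---|---|---|---|
| green | 20 mM | 20.0 mM (fed, over 32.0 h) | 40 h | all but second substrate at the start; second substrate goes in evenly over 32.0 h, the run ends at 40 h |
| red | 20 mM | 20.0 mM | 40 h | everything together in a closed stirred flask, run for 40 h |
| amber | 20 mM | 20.0 mM |  | a single well-mixed tank run continuously and read at steady state, 40 h in it on average |
| ochre | 20 mM (fed, over 32.0 h) | 20.0 mM | 40 h | a stirred flask in which starting material is dosed at a steady rate over 32.0 h without added volume, worked up at 40 h |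

    starting material + free catalyst ⇌ catalyst intermediate A (K1 = 1700 M⁻¹, k1 = 0.048 M⁻¹ s⁻¹)
    reagent + catalyst intermediate A → free catalyst + target (k2 = 0.0013 M⁻¹ s⁻¹)
    second substrate + free catalyst ⇌ catalyst intermediate B (K3 = 660 M⁻¹, k3 = 0.022 M⁻¹ s⁻¹)
    reagent + catalyst intermediate B → free catalyst + second product (k4 = 0.0027 M⁻¹ s⁻¹)
    starting material + reagent → uncatalysed product (k5 = 4.5 × 10⁻⁵ M⁻¹ s⁻¹)
    precatalyst → free catalyst (k6 = 2.1 × 10⁻⁶ s⁻¹)

- the stated concentrations are those of everything mixed, before any reaction; amounts are the same in each set-up
- the feed brings no volume worth counting
- run time (green): 40 h

- the set-up with the highest share of target in all that became target or uncatalysed product, at the outlet or at the end ("none" if the first two lie within 2 percentage points) (green / red / amber / ochre / none)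
- share of target in all that became target or uncatalysed product, at the outlet or at the end, green
- share of target in all that became target or uncatalysed product, at the outlet or at the end, red
- share of target in all that became target or uncatalysed product, at the outlet or at the end, amber
- share of target in all that became target or uncatalysed product, at the outlet or at the end, ochre

Here is the oddity. The constant of the route to target, 0.0013 M⁻¹ s⁻¹, is 28.9 times that of the uncatalysed route, 4.5 × 10⁻⁵ M⁻¹ s⁻¹, yet in red I expect the route to target to run slower on average over the run than the uncatalysed one.

Write the balance of the catalyst, the smallest charge: c(precatalyst) + c(free catalyst) + c(catalyst intermediate A) + c(catalyst intermediate B) = 2.8 mM. Reagent multiplies both routes and cancels, so the large constant is weighed by c(catalyst intermediate A) and the small one by c(starting material).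

Precatalyst has a half-life of 92 h by its opening step alone, so over 40 h the mean opened catalyst is 0.384 mM. Taking binding as at equilibrium with the charged substrates, I put 70.5% of that as catalyst intermediate A. Background loss alone puts mean c(starting material) near 17.6 mM.

My carried quantity is the route ratio S, a selectivity factor: the rate to target over the rate to uncatalysed product, with mean concentrations. It comes to 0.445, and the share is S/(1+S). That gives 30.8% for red. I keep the same S for green, ignoring its dosing: 30.8%.

For ochre I keep the same share of opened catalyst as catalyst intermediate A and let the dosing scale mean c(starting material) by 0.600, so S becomes 0.742 and the share 42.6%. For the amber tank, with that share kept again, I reckon 0.650 mM of opened catalyst and 15.9 mM of starting material, so S is 0.834 and the share 45.5%. My pick is amber.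

The forecast picks amber, with 30.5% for green, 29% for red, 48% for amber and 39% for ochre, saying “The steady-state tank keeps catalyst present at its aged level throughout”. My amber lies below its figure, and my ochre above.

The simulation gives amber as best, with 31.9% for green, 30.3% for red, 47.8% for amber and 39.3% for ochre. Green with 0.70 mM of precatalyst takes S to 0.111, a share of 10.0%, and that flask gives 10.3%. In green itself, the uncatalysed step ran from the start, while precatalyst still held 78.5% of the catalyst at 32.0 h. At 40.0 h, with 17.5% of the catalyst as catalyst intermediate A, the uncatalysed step used reagent at 0.96 of the rate of the step to target.

The constants stand for no real mixture; no experiment stands behind them.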